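The lactone is cut at C3–C4 and at the exocyclic C3=CH bond. Read from the ring oxygen, C4 is the middle carbon of a 3-(4-hydroxy-3-methoxyphenyl)propyl ester (O1–C5H2–C4–CH2Ar) and stands 1,5 to the carbonyl α-carbon C3, while the arylidene on C3 is what an α-phosphonate leaves behind after olefination. A chiral dirhodium carboxylate should therefore convert the 3-arylpropyl diazo(diethoxyphosphoryl)acetate 6 into the γ-butyrolactone in one operation: carbenoid insertion into one enantiotopic C–H of that methylene makes C3–C4, closes the ring, sets C4 and leaves the olefination handle in place. Olefination with silylated syringaldehyde and desilylation complete the route.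

Key step: step 5

Assumption: the sense of induction of Rh2(PTTL)4, dirhodium tetrakis[N-phthaloyl-tert-leucinate], with a diazophosphonoacetate is not established. The route is written for the catalyst enantiomer that gives the (4S) lactone 7, which a test reaction would identify.

Remark on descriptors: the target is (3E,4R). In the phosphono lactone 7 the same spatial arrangement at C4 is named (4S), because phosphorus ranks C3 above C5.

Step 1
Reactants: 1 dihydroconiferyl alcohol, 4-(3-hydroxypropyl)-2-methoxyphenol
Product: 2 tert-butyl{3-[4-(tert-butyldimethylsilyloxy)-3-methoxyphenyl]propoxy}dimethylsilane (bis-silyl ether of 1)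
Conditions: TBSCl (2.5 equiv), imidazole (5 equiv), DMF, rt
Reagents that add atoms: tert-butyldimethylsilyl chloride, CC(C)(C)[Si](C)(C)Cl
Why: Corey-type silylation (silyl chloride activated by imidazole) caps both hydroxyl groups, so no selectivity is asked of this step.

Step 2
Reactants: 2 bis-silyl ether
Product: 3 3-[4-(tert-butyldimethylsilyloxy)-3-methoxyphenyl]propan-1-ol
Conditions: CSA (0.1 equiv), MeOH/CH2Cl2 (1:1), 0 °C
Reagents that add atoms: none
Why: In acid-catalysed methanolysis the primary alkyl silyl ether, with the more basic and less hindered oxygen, is cleaved much faster than the aryl silyl ether, so short treatment at 0 °C should free only the alcohol.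

Step 3
Reactants: 3 phenol-silylated alcohol; 4 diethylphosphonoacetic acid, 2-(diethoxyphosphoryl)acetic acid
Product: 5 3-[4-(tert-butyldimethylsilyloxy)-3-methoxyphenyl]propyl 2-(diethoxyphosphoryl)acetate
Conditions: DCC, DMAP (cat.), CH2Cl2, 0 °C to rt
Reagents that add atoms: none
Why: Steglich esterification, in which the carbodiimide-activated phosphonoacetic acid acylates the primary alcohol while the aryl silyl ether is inert.

Step 4
Reactants: 5 phosphonoacetate ester
Product: 6 3-[4-(tert-butyldimethylsilyloxy)-3-methoxyphenyl]propyl 2-diazo-2-(diethoxyphosphoryl)acetate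
Conditions: NaH, THF, 0 °C; then p-ABSA, 0 °C to rt
Reagents that add atoms: 4-acetamidobenzenesulfonyl azide (p-ABSA), CC(=O)Nc1ccc(cc1)S(=O)(=O)N=[N+]=[N-]
Why: Regitz diazo transfer, in which the sodium salt of the doubly activated methylene attacks the terminal azide nitrogen and the triazene collapses to the diazo compound and the sulfonamide; stoichiometric NaH in THF is used because the aryl silyl ether tolerates it.

Step 5
Reactants: 6 diazophosphonoacetate
Product: 7 diethyl {(4S)-4-[4-(tert-butyldimethylsilyloxy)-3-methoxybenzyl]-2-oxotetrahydrofuran-3-yl}phosphonate (mixture of C3 epimers)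
Conditions: Rh2(PTTL)4 (2 mol %, enantiomer giving 7), CH2Cl2, 40 °C, slow addition of 6
Reagents that add atoms: none
Why: Proposed new method: the dirhodium tetracarboxylate expels N2 from 6 to give an electrophilic rhodium carbenoid flanked by the ester and phosphoryl acceptors, which inserts into a C–H bond of the central methylene of the propyl chain through a concerted, asynchronous three-centre transition state with retention at carbon, forming C3–C4. The closest known reaction types are the racemic dirhodium-catalysed 1,5-insertion of alkyl diazophosphonoacetates to α-phosphono-γ-butyrolactones, the enantioselective dirhodium carboxamidate insertion of 3-arylpropyl diazoacetates into this same methylene, and enantioselective insertions of acceptor/acceptor carbenoids with phthalimido-amino-acid dirhodium carboxylates; the untested element is an enantioselective catalyst acting on a diazophosphonoacetate. The γ-butyrolactone closes by 1,5-insertion, the five ring atoms being the carbenoid carbon, the carbonyl carbon, the ester oxygen and chain carbons 1 and 2. C4 is set by the chiral carboxylate pocket of the catalyst, which must select the pro-S hydrogen of the methylene, while C3 forms as an epimeric mixture that is erased in step 7. The step also needs site selectivity over the O-adjacent C–H (β-lactone) and the benzylic C–H (δ-lactone); this rests on the kinetic preference for five-membered ring formation with only one methylene in the 1,5 position, and the silyl cap on the phenol excludes O–H insertion.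

Step 6
Reactants: 8 syringaldehyde, 4-hydroxy-3,5-dimethoxybenzaldehyde
Product: 9 4-(tert-butyldimethylsilyloxy)-3,5-dimethoxybenzaldehyde
Conditions: TBSCl, imidazole, DMF, rt
Reagents that add atoms: tert-butyldimethylsilyl chloride, CC(C)(C)[Si](C)(C)Cl
Why: Corey-type silylation of the phenol, needed because a phenoxide would deactivate the aldehyde towards the phosphonate anion in step 7.

Step 7
Reactants: 7 phosphono lactone; 9 silylated syringaldehyde
Product: 10 (3E,4R)-3-[4-(tert-butyldimethylsilyloxy)-3,5-dimethoxybenzylidene]-4-[4-(tert-butyldimethylsilyloxy)-3-methoxybenzyl]dihydrofuran-2(3H)-one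
Conditions: LiCl, DBU, MeCN, 0 °C to rt
Reagents that add atoms: none
Why: Horner–Wadsworth–Emmons olefination under Masamune–Roush conditions, in which both C3 epimers of 7 give the same lithium-chelated anion, reversible addition and syn-elimination should favour the more stable E arylidene (aryl trans to the lactone carbonyl), and C4–H is not acidic under these mild conditions, so the stereocentre is carried through.

Step 8
Reactants: 10 bis-silyl ether of the target
Product: 11 (3E,4R)-3-(4-hydroxy-3,5-dimethoxybenzylidene)-4-(4-hydroxy-3-methoxybenzyl)dihydrofuran-2(3H)-one, CNP0351244.1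
Conditions: TBAF, AcOH (1:1), THF, 0 °C
Reagents that add atoms: none
Why: Fluoride-mediated cleavage of both aryl silyl ethers, with acetic acid buffering the phenoxides so that neither migration of the exocyclic double bond into the ring nor epimerisation at C4 is expected and the lactone stays closed.

Compound list
1 | dihydroconiferyl alcohol, 4-(3-hydroxypropyl)-2-methoxyphenol | COc1cc(CCCO)ccc1O | starting material
2 | tert-butyl{3-[4-(tert-butyldimethylsilyloxy)-3-methoxyphenyl]propoxy}dimethylsilane | COc1cc(CCCO[Si](C)(C)C(C)(C)C)ccc1O[Si](C)(C)C(C)(C)C | intermediate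
3 | 3-[4-(tert-butyldimethylsilyloxy)-3-methoxyphenyl]propan-1-ol | COc1cc(CCCO)ccc1O[Si](C)(C)C(C)(C)C | intermediate
4 | diethylphosphonoacetic acid | OC(=O)CP(=O)(OCC)OCC | starting material
5 | 3-[4-(tert-butyldimethylsilyloxy)-3-methoxyphenyl]propyl 2-(diethoxyphosphoryl)acetate | COc1cc(CCCOC(=O)CP(=O)(OCC)OCC)ccc1O[Si](C)(C)C(C)(C)C | intermediate
6 | 3-[4-(tert-butyldimethylsilyloxy)-3-methoxyphenyl]propyl 2-diazo-2-(diethoxyphosphoryl)acetate | COc1cc(CCCOC(=O)C(=[N+]=[N-])P(=O)(OCC)OCC)ccc1O[Si](C)(C)C(C)(C)C | intermediate
7 | diethyl {(4S)-4-[4-(tert-butyldimethylsilyloxy)-3-methoxybenzyl]-2-oxotetrahydrofuran-3-yl}phosphonate, C3 epimers | COc1cc(C[C@H]2COC(=O)C2P(=O)(OCC)OCC)ccc1O[Si](C)(C)C(C)(C)C | intermediate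
8 | syringaldehyde | COc1cc(C=O)cc(OC)c1O | starting material
9 | 4-(tert-butyldimethylsilyloxy)-3,5-dimethoxybenzaldehyde | COc1cc(C=O)cc(OC)c1O[Si](C)(C)C(C)(C)C | intermediate
10 | (3E,4R)-3-[4-(tert-butyldimethylsilyloxy)-3,5-dimethoxybenzylidene]-4-[4-(tert-butyldimethylsilyloxy)-3-methoxybenzyl]dihydrofuran-2(3H)-one | COc1cc(C[C@H]2COC(=O)/C2=C/c2cc(OC)c(O[Si](C)(C)C(C)(C)C)c(OC)c2)ccc1O[Si](C)(C)C(C)(C)C | intermediate
11 | (3E,4R)-3-(4-hydroxy-3,5-dimethoxybenzylidene)-4-(4-hydroxy-3-methoxybenzyl)dihydrofuran-2(3H)-one | COc1cc(C[C@H]2COC(=O)/C2=C/c2cc(OC)c(O)c(OC)c2)ccc1O | target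

Total step count: 8. Longest linear sequence: 7 steps (steps 1, 2, 3, 4, 5, 7, 8 from compound 1); step 6 is a one-step side branch.

Steps most likely to fail

Step 5. The hindered acceptor/acceptor carbenoid may turn over slowly, may insert at the wrong site (O-adjacent or benzylic C–H), or may show weak enantiotopic discrimination at the methylene. The fallback sets the stereocentre by the documented diazoacetate variant and installs the phosphonate afterwards. It sets out from compound 3: acylation with bromoacetyl bromide (pyridine, CH2Cl2, 0 °C) should give 3-[4-(tert-butyldimethylsilyloxy)-3-methoxyphenyl]propyl bromoacetate F1. N,N'-ditosylhydrazine and DBU in THF at 0 °C should convert this into the corresponding diazoacetate F2. Rh2(4R-MPPIM)4, dirhodium tetrakis[methyl 1-(3-phenylpropanoyl)-2-oxoimidazolidine-4(R)-carboxylate], or its mirror image, whichever delivers the R series, in refluxing CH2Cl2 should give (4R)-4-[4-(tert-butyldimethylsilyloxy)-3-methoxybenzyl]dihydrofuran-2(3H)-one F3 by the established enantioselective 1,5-insertion. Deprotonation with LDA at −78 °C and trapping of the enolate at carbon with diethyl chlorophosphite should give the α-phosphonite lactone F4, which air oxidation carries to the phosphonate. The route is rejoined at compound 7.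

Step 7. Addition of the branched phosphonate anion to the hindered, electron-rich aldehyde may be slow, E/Z control may be incomplete, the aldehyde may lose its silyl ether under the base, or the new double bond may migrate into the ring and erase C4. The fallback builds the arylidene by C–C coupling instead of carbonyl olefination. It sets out from compound 7: olefination with paraformaldehyde (KOt-Bu, THF, 0 °C) should give (4R)-4-[4-(tert-butyldimethylsilyloxy)-3-methoxybenzyl]-3-methylenedihydrofuran-2(3H)-one F5. Purchased 4-bromo-2,6-dimethoxyphenol is silylated (TBSCl, imidazole, DMF) to (4-bromo-2,6-dimethoxyphenoxy)(tert-butyl)dimethylsilane F6. Mizoroki–Heck coupling of the two (Pd[P(t-Bu)3]2, Cy2NMe, dioxane, 70 °C) should place the aryl group trans to the lactone carbonyl through syn-carbopalladation and syn-β-hydride elimination, as known for β-substituted α-methylene-γ-butyrolactones. The route is rejoined at compound 10.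

Step 2. The acid methanolysis may not separate the two silyl ethers cleanly: the phenol protection may be lost on long exposure, or bis-silyl ether may remain if the reaction is stopped early. The fallback avoids any selective deprotection by esterifying first and silylating second. It sets out from compound 1: Mitsunobu esterification with compound 4 (PPh3, DIAD, THF, 0 °C to rt), in which the carboxylic acid, being far more acidic than the phenol, acts as the pronucleophile towards the activated primary alcohol, should give 3-(4-hydroxy-3-methoxyphenyl)propyl 2-(diethoxyphosphoryl)acetate F7. Silylation of its phenol (TBSCl, imidazole, DMF) rejoins the route at compound 5.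

Further compounds
F1 | step 5 | 3-[4-(tert-butyldimethylsilyloxy)-3-methoxyphenyl]propyl bromoacetate | COc1cc(CCCOC(=O)CBr)ccc1O[Si](C)(C)C(C)(C)C
F2 | step 5 | 3-[4-(tert-butyldimethylsilyloxy)-3-methoxyphenyl]propyl diazoacetate | COc1cc(CCCOC(=O)C=[N+]=[N-])ccc1O[Si](C)(C)C(C)(C)C
F3 | step 5 | (4R)-4-[4-(tert-butyldimethylsilyloxy)-3-methoxybenzyl]dihydrofuran-2(3H)-one | COc1cc(C[C@H]2COC(=O)C2)ccc1O[Si](C)(C)C(C)(C)C
F4 | step 5 | diethyl {(4S)-4-[4-(tert-butyldimethylsilyloxy)-3-methoxybenzyl]-2-oxotetrahydrofuran-3-yl}phosphonite | COc1cc(C[C@H]2COC(=O)C2P(OCC)OCC)ccc1O[Si](C)(C)C(C)(C)C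
F5 | step 7 | (4R)-4-[4-(tert-butyldimethylsilyloxy)-3-methoxybenzyl]-3-methylenedihydrofuran-2(3H)-one | COc1cc(C[C@H]2COC(=O)C2=C)ccc1O[Si](C)(C)C(C)(C)C
F6 | step 7 | (4-bromo-2,6-dimethoxyphenoxy)(tert-butyl)dimethylsilane | COc1cc(Br)cc(OC)c1O[Si](C)(C)C(C)(C)C
F7 | step 2 | 3-(4-hydroxy-3-methoxyphenyl)propyl 2-(diethoxyphosphoryl)acetate | COc1cc(CCCOC(=O)CP(=O)(OCC)OCC)ccc1O
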